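A direct plan would open both rings of the meso cis,trans,cis-cyclobutane-1,2,3,4-tetracarboxylic dianhydride A1 with the protected (R)-danshensu ester A2 under cinchona-alkaloid control, to give the C1/C2 diester C3/C4 diacid A3.
It would then change each free carboxyl group, by way of a thioester, the dialdehyde A4 and the dialkyne A5, into a catechol ring (cobalt-catalysed Diels–Alder reaction with a 2,3-bis(silyloxy)butadiene, then dehydrogenation) and would end with deprotection.
The twofold anhydride opening would be its weakest step: a hindered secondary α-hydroxy ester would have to pick one carbonyl group out of four, twice, without precedent.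
The change of carboxyl into formyl and ethynyl groups would come next: basic reagents would meet cyclobutane aldehydes that lie cis to an ester and could epimerise towards the all-trans ring.
The making of two benzene rings from carboxyl groups would add about five operations and no complexity, since these carbons could arrive as ready-made aryl groups.

The new route would read the ring as the union of two symmetric alkenes: C1 and C2 carry trans ester groups, C3 and C4 trans aryl groups, and each ester is cis to its neighbouring aryl group, which is the pattern of a suprafacial addition of an (E)-butenedioate (C1–C2) to an (E)-stilbene (C3–C4). The key step would be the crossed [2+2] photocycloaddition of a tetrabenzyloxystilbene with the fumarate of two protected (R)-danshensu units; it would close the cyclobutane, form C1–C4 and C2–C3 and set all four ring stereocentres at once, with the ester residues of the target as the only chiral controllers. No anhydride opening, no formyl intermediate and no arene construction would remain.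

Key step: step 4

Assumption: the sense of the facial induction that the two (R)-configured ester residues exert in step 4 is not fixed by precedent. The route is written for addition to the Re,Re face of the fumarate; if the other face were preferred, the same stereochemically pure cycloadduct would still be isolated, in lower amount, because the two adducts are diastereomers.

Step 1
Reactants: 1 (R)-danshensu, (2R)-3-(3,4-dihydroxyphenyl)-2-hydroxypropanoic acid
Product: 2 benzyl (2R)-3-[3,4-bis(benzyloxy)phenyl]-2-hydroxypropanoate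
Conditions: BnBr (3.3 equiv), K2CO3 (3.5 equiv), DMF, 0 °C → rt, argon
Reagents that add atoms: benzyl bromide, BrCc1ccccc1
Why: Williamson-type O-benzylation, in which carbonate deprotonates only the carboxylic acid and the two phenols, so that three benzyl groups go to these oxygens while the far less acidic secondary hydroxyl group stays free and the (R) centre, none of whose bonds is broken, is kept.

Step 2
Reactants: 2 benzyl (2R)-3-[3,4-bis(benzyloxy)phenyl]-2-hydroxypropanoate (two molecules incorporated); 3 fumaryl chloride, (2E)-but-2-enedioyl dichloride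
Product: 5 bis[(2R)-1-(benzyloxy)-3-[3,4-bis(benzyloxy)phenyl]-1-oxopropan-2-yl] (2E)-but-2-enedioate, via mono-ester acid chloride 4 (not isolated)
Conditions: 3 (1.0 equiv), 2 (2.1 equiv), pyridine (2.5 equiv), DMAP (5 mol %), CH2Cl2, −20 °C → rt
Reagents that add atoms: none
Why: Twofold acylation of the alcohol by the acid chloride through the N-acylpyridinium ion (Einhorn conditions with DMAP catalysis), in which neither the carbinol C–O bond nor the E double bond is touched, so that both (R) centres and the fumarate geometry are carried into 5.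

Step 3
Reactants: 6 3,4-bis(benzyloxy)benzaldehyde (two molecules incorporated)
Product: 7 (E)-1,2-bis[3,4-bis(benzyloxy)phenyl]ethene
Conditions: TiCl4 (2.2 equiv), Zn dust (4.5 equiv), THF, 0 °C → reflux; aq. K2CO3 work-up; recrystallisation
Reagents that add atoms: none
Why: McMurry coupling, in which low-valent titanium made from TiCl4 and Zn joins two aldehyde molecules reductively and removes both oxygens on heating, aromatic aldehydes giving mainly the more stable E alkene, which should crystallise from the crude product, while the aryl benzyl ethers are not attacked.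

Step 4
Reactants: 5 bis(danshensu) fumarate (excess, recovered); 7 (E)-tetrabenzyloxystilbene
Product: 8 bis[(2R)-1-(benzyloxy)-3-[3,4-bis(benzyloxy)phenyl]-1-oxopropan-2-yl] (1R,2R,3R,4R)-3,4-bis[3,4-bis(benzyloxy)phenyl]cyclobutane-1,2-dicarboxylate (decabenzyl-protected target)
Conditions: 7 (0.05 M), 5 (3 equiv), degassed toluene, −20 °C, hν (365 nm), argon; chromatography (5 recovered), crystallisation
Reagents that add atoms: none
Why: Light of 365 nm is absorbed only by the stilbene 7 and its charge-transfer complex with the electron-poor fumarate 5, and the singlet excited donor–acceptor pair (exciplex), in which each aryl ring of 7 is stacked over an ester carbonyl group of 5, collapses by suprafacial [2+2] cycloaddition that forms the bonds C1–C4 and C2–C3. The closest known reaction type is the singlet-exciplex [2+2] photocycloaddition of (E)-stilbene with dialkyl fumarates, fumarates of chiral alcohols included, which gives this μ-truxinate arrangement. The cyclobutane is the only ring closed, by intermolecular [2+2] union of the two C=C bonds. Since the singlet complex collapses faster than either double bond can rotate, C1/C2 trans follows from the E geometry of 5 and C3/C4 trans from that of 7, the cis relations C1/C4 and C2/C3 follow from the stacked geometry, and the absolute configuration (1R,2R,3R,4R) follows from addition to the Re,Re face of 5, which the two (R) carbinol centres, exchanged by the twofold axis perpendicular to the fumarate plane and lying under the stacked aryl rings, should bias cooperatively. The step needs face selectivity only, because both partners are twofold-symmetric and no regiochemical question arises, and excess 5, low temperature and a non-polar solvent favour capture of excited 7 over its E–Z isomerisation, while 8 does not absorb at 365 nm and is not cleaved again. Whatever the level of induction, the adduct of the other face is a diastereomer of 8 and should be removed by chromatography or crystallisation, so that the stereochemical purity of 8 rests on the (R) centres brought in with 1.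

Step 5
Reactants: 8 decabenzyl-protected target
Product: 9 CNP0163929.1, bis[(1R)-1-carboxy-2-(3,4-dihydroxyphenyl)ethyl] (1R,2R,3R,4R)-3,4-bis(3,4-dihydroxyphenyl)cyclobutane-1,2-dicarboxylate
Conditions: H2 (1 atm), Pd/C (10 wt %), THF–MeOH (1:1), rt; filtration under argon; C18 chromatography (H2O–MeCN, 0.1 % HCO2H), lyophilisation
Reagents that add atoms: none
Why: Heterogeneous hydrogenolysis of benzylic C–O bonds, which should free the eight phenols and the two carboxyl groups under neutral conditions, while the two ester links to the cyclobutane are non-benzylic alkyl esters and the epimerisable centres C1 and C2 never meet a base, so that no stereocentre is touched.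

Compound list
1 | (R)-danshensu, (2R)-3-(3,4-dihydroxyphenyl)-2-hydroxypropanoic acid | O[C@H](Cc1ccc(O)c(O)c1)C(=O)O | starting material
2 | benzyl (2R)-3-[3,4-bis(benzyloxy)phenyl]-2-hydroxypropanoate | O[C@H](Cc1ccc(OCc2ccccc2)c(OCc2ccccc2)c1)C(=O)OCc1ccccc1 | intermediate
3 | fumaryl chloride, (2E)-but-2-enedioyl dichloride | O=C(Cl)/C=C/C(=O)Cl | starting material
4 | (2R)-1-(benzyloxy)-3-[3,4-bis(benzyloxy)phenyl]-1-oxopropan-2-yl (2E)-4-chloro-4-oxobut-2-enoate (mono-ester acid chloride) | O=C(Cl)/C=C/C(=O)O[C@H](Cc1ccc(OCc2ccccc2)c(OCc2ccccc2)c1)C(=O)OCc1ccccc1 | intermediate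
5 | bis[(2R)-1-(benzyloxy)-3-[3,4-bis(benzyloxy)phenyl]-1-oxopropan-2-yl] (2E)-but-2-enedioate | O=C(O[C@H](Cc1ccc(OCc2ccccc2)c(OCc2ccccc2)c1)C(=O)OCc1ccccc1)/C=C/C(=O)O[C@H](Cc1ccc(OCc2ccccc2)c(OCc2ccccc2)c1)C(=O)OCc1ccccc1 | intermediate
6 | 3,4-bis(benzyloxy)benzaldehyde | O=Cc1ccc(OCc2ccccc2)c(OCc2ccccc2)c1 | starting material
7 | (E)-1,2-bis[3,4-bis(benzyloxy)phenyl]ethene | c1(/C=C/c2ccc(OCc3ccccc3)c(OCc3ccccc3)c2)ccc(OCc2ccccc2)c(OCc2ccccc2)c1 | intermediate
8 | bis[(2R)-1-(benzyloxy)-3-[3,4-bis(benzyloxy)phenyl]-1-oxopropan-2-yl] (1R,2R,3R,4R)-3,4-bis[3,4-bis(benzyloxy)phenyl]cyclobutane-1,2-dicarboxylate | O=C(O[C@H](Cc1ccc(OCc2ccccc2)c(OCc2ccccc2)c1)C(=O)OCc1ccccc1)[C@H]1[C@H](C(=O)O[C@H](Cc2ccc(OCc3ccccc3)c(OCc3ccccc3)c2)C(=O)OCc2ccccc2)[C@H](c2ccc(OCc3ccccc3)c(OCc3ccccc3)c2)[C@H]1c1ccc(OCc2ccccc2)c(OCc2ccccc2)c1 | intermediate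
9 | CNP0163929.1, bis[(1R)-1-carboxy-2-(3,4-dihydroxyphenyl)ethyl] (1R,2R,3R,4R)-3,4-bis(3,4-dihydroxyphenyl)cyclobutane-1,2-dicarboxylate | O=C(O[C@H](Cc1ccc(O)c(O)c1)C(=O)O)[C@H]1[C@H](C(=O)O[C@H](Cc2ccc(O)c(O)c2)C(=O)O)[C@H](c2ccc(O)c(O)c2)[C@H]1c1ccc(O)c(O)c1 | target

Total step count: 5. Longest linear sequence: 4 steps (steps 1, 2, 4 and 5; step 3 is a one-step side branch).

Steps most likely to fail

Step 4. The two (R)-configured residues may discriminate the faces of the fumarate only weakly, or in the opposite sense. The short-lived excited stilbene may also be lost to E–Z isomerisation or to electron transfer without ring closure. The fallback needs neither light nor auxiliary induction and uses known chemistry; it sets out from alcohol 2 and comes back at 8. (1R,2R)-Cyclobutane-1,2-dicarboxylic acid F1, obtained by classical resolution of the commercial racemic trans-diacid, would be converted ((COCl)2, cat. DMF, CH2Cl2; then 8-aminoquinoline, Et3N) into (1R,2R)-N,N'-di(quinolin-8-yl)cyclobutane-1,2-dicarboxamide F2. A twofold aminoquinoline-directed C–H arylation (Pd(OAc)2, AgOAc, 1,2-bis(benzyloxy)-4-iodobenzene, toluene, 100 °C) should place one aryl group on C4 cis to the C1 amide and one on C3 cis to the C2 amide, each by way of a five-membered palladacycle. This should give (1R,2R,3R,4R)-3,4-bis[3,4-bis(benzyloxy)phenyl]-N,N'-di(quinolin-8-yl)cyclobutane-1,2-dicarboxamide F3, whose ring configuration follows from that of F1. Acylation on nitrogen with Boc2O and DMAP (MeCN, 60 °C) should give the bis(N-Boc) amide F4. Cleavage with LiOH and H2O2 (THF–H2O, 0 °C) should give (1R,2R,3R,4R)-3,4-bis[3,4-bis(benzyloxy)phenyl]cyclobutane-1,2-dicarboxylic acid F5. Steglich esterification of F5 with 2 (EDC·HCl, DMAP cat., CH2Cl2, 0 °C) should give 8.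

Step 5. The tenfold hydrogenolysis may stall when partly debenzylated, poorly soluble intermediates precipitate on the catalyst. The strained, doubly benzylic C3–C4 bond may be hydrogenolysed, and the four catechols may oxidise in air during isolation. The fallback sets out from 8 and comes back at 9, and it makes no new compound (F0). It is a non-reductive debenzylation with BCl3 (excess) and pentamethylbenzene as benzyl cation scavenger in CH2Cl2 at −78 °C, quenched with MeOH. This should cleave the aryl benzyl ethers and benzyl esters by Lewis-acid-assisted ionisation of the benzylic C–O bonds, and it cannot open the ring reductively.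

Step 2. The second acylation of the poorly nucleophilic α-hydroxy ester may remain incomplete, fumaryl chloride may be lost to coloured pyridine adducts, and the amine may add to the activated double bond. The fallback sets out from 2 and comes back at 5; it forms the C=C bond in place of the two C–O bonds. Acylation of 2 with acryloyl chloride (Et3N, CH2Cl2, −20 °C) should give the acrylate (2R)-1-(benzyloxy)-3-[3,4-bis(benzyloxy)phenyl]-1-oxopropan-2-yl prop-2-enoate F6. Self-metathesis of F6 with the second-generation Hoveyda–Grubbs catalyst (5 mol %) in refluxing CH2Cl2 under an argon sweep should give the E-configured diester 5 with loss of ethylene.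

Further compounds
F1 | step 4 | (1R,2R)-cyclobutane-1,2-dicarboxylic acid | O=C(O)[C@H]1[C@H](C(=O)O)CC1
F2 | step 4 | (1R,2R)-N,N'-di(quinolin-8-yl)cyclobutane-1,2-dicarboxamide | O=C(Nc1cccc2cccnc12)[C@H]1[C@H](C(=O)Nc2cccc3cccnc23)CC1
F3 | step 4 | (1R,2R,3R,4R)-3,4-bis[3,4-bis(benzyloxy)phenyl]-N,N'-di(quinolin-8-yl)cyclobutane-1,2-dicarboxamide | O=C(Nc1cccc2cccnc12)[C@H]1[C@H](C(=O)Nc2cccc3cccnc23)[C@H](c2ccc(OCc3ccccc3)c(OCc3ccccc3)c2)[C@H]1c1ccc(OCc2ccccc2)c(OCc2ccccc2)c1
F4 | step 4 | bis(N-Boc) derivative of F3, di-tert-butyl N,N'-[(1R,2R,3R,4R)-3,4-bis[3,4-bis(benzyloxy)phenyl]cyclobutane-1,2-dicarbonyl]bis[N-(quinolin-8-yl)carbamate] | O=C(N(C(=O)OC(C)(C)C)c1cccc2cccnc12)[C@H]1[C@H](C(=O)N(C(=O)OC(C)(C)C)c2cccc3cccnc23)[C@H](c2ccc(OCc3ccccc3)c(OCc3ccccc3)c2)[C@H]1c1ccc(OCc2ccccc2)c(OCc2ccccc2)c1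
F5 | step 4 | (1R,2R,3R,4R)-3,4-bis[3,4-bis(benzyloxy)phenyl]cyclobutane-1,2-dicarboxylic acid | O=C(O)[C@H]1[C@H](C(=O)O)[C@H](c2ccc(OCc3ccccc3)c(OCc3ccccc3)c2)[C@H]1c1ccc(OCc2ccccc2)c(OCc2ccccc2)c1
F0 | step 5 | none | none
F6 | step 2 | (2R)-1-(benzyloxy)-3-[3,4-bis(benzyloxy)phenyl]-1-oxopropan-2-yl prop-2-enoate | C=CC(=O)O[C@H](Cc1ccc(OCc2ccccc2)c(OCc2ccccc2)c1)C(=O)OCc1ccccc1
A1 | direct plan | cis,trans,cis-cyclobutane-1,2,3,4-tetracarboxylic 1,4:2,3-dianhydride (meso) | O=C2[C@H]1[C@H](C3=O)[C@H](C(=O)O3)[C@H]1C(=O)O2
A2 | direct plan | tert-butyl (2R)-3-[3,4-bis(tert-butyldimethylsilyloxy)phenyl]-2-hydroxypropanoate | O[C@H](Cc1ccc(O[Si](C)(C)C(C)(C)C)c(O[Si](C)(C)C(C)(C)C)c1)C(=O)OC(C)(C)C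
A3 | direct plan | (1R,2R,3R,4R)-cyclobutane-1,2,3,4-tetracarboxylic acid esterified at the C1 and C2 carboxyls with A2, free acids on C3 and C4 | O=C(O[C@H](Cc1ccc(O[Si](C)(C)C(C)(C)C)c(O[Si](C)(C)C(C)(C)C)c1)C(=O)OC(C)(C)C)[C@H]1[C@H](C(=O)O[C@H](Cc2ccc(O[Si](C)(C)C(C)(C)C)c(O[Si](C)(C)C(C)(C)C)c2)C(=O)OC(C)(C)C)[C@H](C(=O)O)[C@H]1C(=O)O
A4 | direct plan | C3/C4 dialdehyde derived from A3 (3,4-diformyl compound) | O=C(O[C@H](Cc1ccc(O[Si](C)(C)C(C)(C)C)c(O[Si](C)(C)C(C)(C)C)c1)C(=O)OC(C)(C)C)[C@H]1[C@H](C(=O)O[C@H](Cc2ccc(O[Si](C)(C)C(C)(C)C)c(O[Si](C)(C)C(C)(C)C)c2)C(=O)OC(C)(C)C)[C@H](C=O)[C@H]1C=O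
A5 | direct plan | C3/C4 dialkyne derived from A4 (3,4-diethynyl compound) | O=C(O[C@H](Cc1ccc(O[Si](C)(C)C(C)(C)C)c(O[Si](C)(C)C(C)(C)C)c1)C(=O)OC(C)(C)C)[C@H]1[C@H](C(=O)O[C@H](Cc2ccc(O[Si](C)(C)C(C)(C)C)c(O[Si](C)(C)C(C)(C)C)c2)C(=O)OC(C)(C)C)[C@H](C#C)[C@H]1C#C
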